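**Retrosynthetic overview**

1. The epoxy aldehyde comes from Sharpless epoxidation and oxidation of a (13E)-allylic alcohol, itself made by methylalumination/hydroxymethylation of a terminal alkyne carried through the route.
2. The 3α-acetate comes from equatorial hydride delivery to a C3 ketone; the 8(17)-alkene from syn-elimination of a C8 selenoxide; the C4 quaternary centre from methylation of the ring β-keto ester anti to C20.
3. Key step: enantioselective phenylselanyl group-transfer radical bicyclization of an acyclic α-seleno β-keto ester dienyne. Ring A closes first (C4–C5), ring B second (C9–C10), in one operation that sets C5, C9 and C10.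
4. The acyclic precursor comes from a crossed Claisen condensation after two rounds of isopropenyl Grignard addition and Johnson–Claisen rearrangement starting from pent-4-ynal (both alkenes E).

Assumptions: pent-4-ynal is bought as such; the enantiomer of the ligand in step 7 is chosen so that the normal series is formed; bicyclic compounds are named on the labdane skeleton (normal series: 5α-H, 9α-H, 10β-CH3; C18 = 4α substituent, C19 = 4β substituent).

**Route**

Step 1
Reactants: 1 pent-4-ynal; 2 isopropenylmagnesium bromide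
Product: 3 rac-2-methylhept-1-en-6-yn-3-ol
Conditions: THF, −78 → 0 °C; H2O
Reagents that add atoms: none
Why: Grignard 1,2-addition to the aldehyde is far faster at −78 °C than deprotonation of the alkyne C–H, and the racemic carbinol centre is erased in step 2.

Step 2
Reactants: 3 rac-2-methylhept-1-en-6-yn-3-ol; 4 trimethyl orthoacetate
Product: 5 methyl (4E)-4-methylnon-4-en-8-ynoate
Conditions: EtCO2H (cat.), excess 4, 110 → 140 °C, MeOH distilled off
Reagents that add atoms: none
Why: Johnson–Claisen orthoester rearrangement through a chair transition state with the carbinol substituent equatorial gives the (E)-trisubstituted alkene with high selectivity.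

Step 3
Reactants: 5 methyl (4E)-4-methylnon-4-en-8-ynoate; 2 isopropenylmagnesium bromide
Product: 7 rac-(6E)-2,6-dimethylundeca-1,6-dien-10-yn-3-ol, via aldehyde 6 (not isolated)
Conditions: iBu2AlH (1.05 equiv), CH2Cl2, −78 °C; then 2 (2.5 equiv), THF, −78 → 0 °C; H2O
Reagents that add atoms: none
Why: Partial reduction gives an aluminium hemiacetal that is stable at −78 °C and releases the aldehyde only as the Grignard reagent traps it (one-pot reduction/1,2-addition); the new carbinol centre is racemic and is erased in step 4.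

Step 4
Reactants: 7 rac-(6E)-2,6-dimethylundeca-1,6-dien-10-yn-3-ol; 4 trimethyl orthoacetate
Product: 8 methyl (4E,8E)-4,8-dimethyltrideca-4,8-dien-12-ynoate
Conditions: EtCO2H (cat.), excess 4, 110 → 140 °C, MeOH distilled off
Reagents that add atoms: none
Why: A second Johnson–Claisen rearrangement sets the second (E)-trisubstituted alkene by the same chair preference.

Step 5
Reactants: 8 methyl (4E,8E)-4,8-dimethyltrideca-4,8-dien-12-ynoate; 9 methyl acetate
Product: 11 methyl (6E,10E)-6,10-dimethyl-3-oxopentadeca-6,10-dien-14-ynoate, via lithium enolate 10 (not isolated)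
Conditions: LiN(iPr)2 (LDA, 3.5 equiv), 9 (3.6 equiv), THF, −78 °C; then 8, −78 → 0 °C; 1 M HCl
Reagents that add atoms: none
Why: Crossed Claisen condensation: the preformed ester enolate acylates on 8 and the β-keto ester is drawn off as its stabilized enolate, which drives the reaction.

Step 6
Reactants: 11 methyl (6E,10E)-6,10-dimethyl-3-oxopentadeca-6,10-dien-14-ynoate
Product: 13 rac-methyl (6E,10E)-6,10-dimethyl-3-oxo-2-(phenylselanyl)pentadeca-6,10-dien-14-ynoate, via sodium enolate 12 (not isolated)
Conditions: NaH, THF, 0 °C; then PhSeCl (1.0 equiv), −78 °C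
Reagents that add atoms: benzeneselenenyl chloride, Cl[Se]c1ccccc1
Why: C-selenenylation of the β-keto ester enolate is much faster than addition of PhSeCl to the trisubstituted alkenes, and the new racemic centre becomes the planar radical centre in step 7.

Step 7
Reactants: 13 rac-methyl (6E,10E)-6,10-dimethyl-3-oxo-2-(phenylselanyl)pentadeca-6,10-dien-14-ynoate
Product: 14 methyl 3-oxo-8ξ-(phenylselanyl)-15,16,19-trinorlabd-13-yn-18-oate
Conditions: Mg(ClO4)2 (0.5 equiv), C2-symmetric 2,2'-(propane-2,2-diyl)bis(4-tert-butyl-4,5-dihydro-1,3-oxazole) (0.55 equiv, used as whichever enantiomer delivers 14), 4 Å MS, toluene, hν (Hg lamp, Pyrex), −45 °C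
Reagents that add atoms: none
Why: In this chiral-Lewis-acid-catalysed group-transfer radical polyene cyclization, C–Se homolysis gives the magnesium-chelated β-keto ester radical with one face blocked by the bisoxazoline, so 6-endo attack on C5 and then 6-endo attack of the C10 radical on C9 through an all-chair array give the trans-decalin (5α-H, 10β-CH3, equatorial C9 chain) in the normal absolute series, and PhSe transfer from 13 to the tertiary C8 radical carries the chain faster than attack on the alkyne at −45 °C.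

Step 8
Reactants: 14 methyl 3-oxo-8ξ-(phenylselanyl)-15,16,19-trinorlabd-13-yn-18-oate
Product: 15 methyl 3-oxo-8ξ-(phenylselanyl)-15,16-dinorlabd-13-yn-19-oate
Conditions: MeI (5 equiv), K2CO3 (3 equiv), acetone, 23 °C
Reagents that add atoms: iodomethane, CI
Why: C-alkylation of the ring β-keto ester enolate takes place on the α face, anti to the axial C10 methyl group, which sets C4 with 4α-CH3 and axial 4β-CO2Me.

Step 9
Reactants: 15 methyl 3-oxo-8ξ-(phenylselanyl)-15,16-dinorlabd-13-yn-19-oate
Product: 17 methyl 3-oxo-15,16-dinorlabd-8(17)-en-13-yn-19-oate, via selenoxide 16 (not isolated)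
Conditions: mCPBA (1.05 equiv), CH2Cl2, −78 °C; then Et3N, −78 → 23 °C
Reagents that add atoms: none
Why: Selenoxide syn-elimination needs a planar five-membered transition state that only the freely rotating C17 methyl group reaches easily (as in Cope eliminations of 1-methylcyclohexyl amine oxides), so both C8 epimers give the exocyclic alkene, and selenium is oxidized at −78 °C before alkyne or ketone.

Step 10
Reactants: 17 methyl 3-oxo-15,16-dinorlabd-8(17)-en-13-yn-19-oate
Product: 19 methyl 3α-acetoxy-15,16-dinorlabd-8(17)-en-13-yn-19-oate, via lithium alkoxide 18 (not isolated)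
Conditions: LiBH(s-Bu)3 (L-Selectride, 1.2 equiv), THF, −78 °C; then Ac2O, DMAP, −78 → 23 °C
Reagents that add atoms: acetic anhydride, CC(=O)OC(C)=O
Why: The bulky hydride attacks the C3 ketone from the equatorial direction (as with other 4,4-disubstituted 3-keto terpenoids), which sets C3 as the axial 3α-alkoxide, and this is acetylated in the same flask (reductive acylation).

Step 11
Reactants: 19 methyl 3α-acetoxy-15,16-dinorlabd-8(17)-en-13-yn-19-oate
Product: 21 methyl (13E)-3α-acetoxy-15-hydroxylabda-8(17),13-dien-19-oate, via alkenylalane 20 (not isolated)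
Conditions: AlMe3 (3 equiv), Cp2ZrCl2 (0.2 equiv), H2O (1 equiv), CH2Cl2, −23 °C; then (CH2O)n, THF, 0 → 23 °C; aqueous work-up
Reagents that add atoms: trimethylaluminium, C[Al](C)C; formaldehyde (as paraformaldehyde), C=O
Why: Negishi zirconium-catalysed methylalumination adds CH3 and Al syn across the terminal alkyne with Al at the terminus, and the alkenylalane is hydroxymethylated with retention to give the (13E)-alcohol, the short water-accelerated reaction at −23 °C sparing acetate and ester.

Step 12
Reactants: 21 methyl (13E)-3α-acetoxy-15-hydroxylabda-8(17),13-dien-19-oate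
Product: 22 methyl (13R,14R)-3α-acetoxy-13,14-epoxy-15-hydroxylabd-8(17)-en-19-oate
Conditions: Ti(OiPr)4 (10 mol %), D-(−)-diethyl tartrate (12 mol %), t-BuOOH, 4 Å MS, CH2Cl2, −20 °C
Reagents that add atoms: tert-butyl hydroperoxide, CC(C)(C)OO
Why: Sharpless asymmetric epoxidation with the D-tartrate delivers oxygen to the face that gives the (13R,14R) epoxy alcohol (the (2R,3R) sense known for geraniol-type alcohols), and only the allylic-alcohol alkene reacts.

Step 13
Reactants: 22 methyl (13R,14R)-3α-acetoxy-13,14-epoxy-15-hydroxylabd-8(17)-en-19-oate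
Product: 23 methyl (13R,14S)-3α-acetoxy-13,14-epoxy-15-oxolabd-8(17)-en-19-oate
Conditions: Dess–Martin periodinane, NaHCO3, CH2Cl2, 0 → 23 °C
Reagents that add atoms: none
Why: Buffered Dess–Martin oxidation turns the primary alcohol into the α,β-epoxy aldehyde without opening the epoxide, and the C14 descriptor changes from R to S only through the priority rules.

**Compound list**

1 | pent-4-ynal | C#CCCC=O | starting material
2 | isopropenylmagnesium bromide (prop-1-en-2-ylmagnesium bromide) | CC(=C)[Mg]Br | starting material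
3 | rac-2-methylhept-1-en-6-yn-3-ol | C=C(C)C(O)CCC#C | intermediate
4 | trimethyl orthoacetate (1,1,1-trimethoxyethane) | CC(OC)(OC)OC | starting material
5 | methyl (4E)-4-methylnon-4-en-8-ynoate | COC(=O)CC/C(C)=C/CCC#C | intermediate
6 | (4E)-4-methylnon-4-en-8-ynal | O=CCC/C(C)=C/CCC#C | intermediate (not isolated)
7 | rac-(6E)-2,6-dimethylundeca-1,6-dien-10-yn-3-ol | C=C(C)C(O)CC/C(C)=C/CCC#C | intermediate
8 | methyl (4E,8E)-4,8-dimethyltrideca-4,8-dien-12-ynoate | COC(=O)CC/C(C)=C/CC/C(C)=C/CCC#C | intermediate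
9 | methyl acetate | COC(C)=O | starting material
10 | lithium enolate of methyl acetate (lithium 1-methoxyethen-1-olate) | [Li+].C=C([O-])OC | intermediate (not isolated)
11 | methyl (6E,10E)-6,10-dimethyl-3-oxopentadeca-6,10-dien-14-ynoate | COC(=O)CC(=O)CC/C(C)=C/CC/C(C)=C/CCC#C | intermediate
12 | sodium enolate of 11 | [Na+].COC(=O)C=C([O-])CC/C(C)=C/CC/C(C)=C/CCC#C | intermediate (not isolated)
13 | rac-methyl (6E,10E)-6,10-dimethyl-3-oxo-2-(phenylselanyl)pentadeca-6,10-dien-14-ynoate | COC(=O)C([Se]c1ccccc1)C(=O)CC/C(C)=C/CC/C(C)=C/CCC#C | intermediate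
14 | methyl 3-oxo-8ξ-(phenylselanyl)-15,16,19-trinorlabd-13-yn-18-oate (ring β-keto ester with C4–H and equatorial ester, in equilibrium with its enol; C8 epimers) | CC1([Se]c2ccccc2)CC[C@@H]2[C@](C)(CCC(=O)[C@H]2C(=O)OC)[C@H]1CCC#C | intermediate
15 | methyl 3-oxo-8ξ-(phenylselanyl)-15,16-dinorlabd-13-yn-19-oate (4α-CH3, 4β-CO2Me; C8 epimers) | CC1([Se]c2ccccc2)CC[C@@H]2[C@](C)(CCC(=O)[C@]2(C)C(=O)OC)[C@H]1CCC#C | intermediate
16 | methyl 3-oxo-8ξ-(phenylseleninyl)-15,16-dinorlabd-13-yn-19-oate (selenoxide) | CC1([Se](=O)c2ccccc2)CC[C@@H]2[C@](C)(CCC(=O)[C@]2(C)C(=O)OC)[C@H]1CCC#C | intermediate (not isolated)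
17 | methyl 3-oxo-15,16-dinorlabd-8(17)-en-13-yn-19-oate | C=C1CC[C@@H]2[C@](C)(CCC(=O)[C@]2(C)C(=O)OC)[C@H]1CCC#C | intermediate
18 | lithium 3α-alkoxide of methyl 3α-hydroxy-15,16-dinorlabd-8(17)-en-13-yn-19-oate | C=C1CC[C@@H]2[C@](C)(CC[C@@H]([O-])[C@]2(C)C(=O)OC)[C@H]1CCC#C.[Li+] | intermediate (not isolated)
19 | methyl 3α-acetoxy-15,16-dinorlabd-8(17)-en-13-yn-19-oate | C=C1CC[C@@H]2[C@](C)(CC[C@@H](OC(C)=O)[C@]2(C)C(=O)OC)[C@H]1CCC#C | intermediate
20 | [(13E)-3α-acetoxy-19-methoxy-19-oxo-15-norlabda-8(17),13-dien-14-yl]dimethylalane | C=C1CC[C@@H]2[C@](C)(CC[C@@H](OC(C)=O)[C@]2(C)C(=O)OC)[C@H]1CC/C(C)=C/[Al](C)C | intermediate (not isolated)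
21 | methyl (13E)-3α-acetoxy-15-hydroxylabda-8(17),13-dien-19-oate | C=C1CC[C@@H]2[C@](C)(CC[C@@H](OC(C)=O)[C@]2(C)C(=O)OC)[C@H]1CC/C(C)=C/CO | intermediate
22 | methyl (13R,14R)-3α-acetoxy-13,14-epoxy-15-hydroxylabd-8(17)-en-19-oate | C=C1CC[C@@H]2[C@](C)(CC[C@@H](OC(C)=O)[C@]2(C)C(=O)OC)[C@H]1CC[C@@]1(C)O[C@@H]1CO | intermediate
23 | methyl (13R,14S)-3α-acetoxy-13,14-epoxy-15-oxolabd-8(17)-en-19-oate (CNP0145900.1; 3R,4R,5R,9S,10R,13R,14S) | C=C1CC[C@@H]2[C@](C)(CC[C@@H](OC(C)=O)[C@]2(C)C(=O)OC)[C@H]1CC[C@@]1(C)O[C@@H]1C=O | target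

**Count and risks**

Total step count: 13. Longest linear sequence: 13 (fully linear from 1).

Three steps most likely to fail:

Step 7 (key bicyclization). The risks are a low enantiomeric excess with this substrate, and attack of the C8 radical or of PhSe radicals on the terminal alkyne. The fallback changes the radical chemistry to an oxidative free-radical cyclization with the C4 methyl group already in place, and moves absolute control to a reagent-controlled reduction. It sets out from 8. Crossed Claisen condensation of 8 with the lithium enolate of methyl propanoate (LiN(iPr)2, THF, −78 → 0 °C) gives rac-methyl (6E,10E)-2,6,10-trimethyl-3-oxopentadeca-6,10-dien-14-ynoate F3. Mn(OAc)3·2H2O (2.2 equiv) and Cu(OAc)2·H2O (1 equiv) in degassed AcOH at 23 °C cyclize it through the non-chelated radical (ester anti to the ketone, hence axial CO2Me); divalent copper oxidizes the C8 radical to the exocyclic alkene. This gives rac-methyl 3-oxo-15,16-dinorlabd-8(17)-en-13-yn-19-oate F4. Catecholborane with (S)-2-methyl-CBS-oxazaborolidine in toluene at −78 °C reduces both enantiomers under catalyst control to the (3R) alcohol. The ketone of the normal series gives methyl 3α-hydroxy-15,16-dinorlabd-8(17)-en-13-yn-19-oate F5. Its mirror image gives the diastereomeric equatorial alcohol methyl (3R)-3-hydroxy-ent-15,16-dinorlabd-8(17)-en-13-yn-19-oate F6, which is removed by chromatography. Acetylation of F5 (Ac2O, DMAP, pyridine) comes back to the route at 19.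

Step 11 (methylalumination beside the C3 acetate). The risk is that AlMe3 attacks the acetate before the alkyne is consumed. The fallback carries C3 as the free alcohol (an inert aluminium alkoxide during carbometalation) and acetylates last. It sets out from 17. LiBH(s-Bu)3 in THF at −78 °C with aqueous work-up gives methyl 3α-hydroxy-15,16-dinorlabd-8(17)-en-13-yn-19-oate F7 (same structure as F5). AlMe3 (4 equiv) and Cp2ZrCl2 in CH2Cl2, then (CH2O)n, give methyl (13E)-3α,15-dihydroxylabda-8(17),13-dien-19-oate F8. Ti(OiPr)4, D-(−)-diethyl tartrate and t-BuOOH at −20 °C give methyl (13R,14R)-13,14-epoxy-3α,15-dihydroxylabd-8(17)-en-19-oate F9. TEMPO with PhI(OAc)2 in CH2Cl2 oxidizes only the primary alcohol to methyl (13R,14S)-13,14-epoxy-3α-hydroxy-15-oxolabd-8(17)-en-19-oate F10. Ac2O, DMAP and pyridine at 0 → 23 °C acetylate the hindered axial alcohol and come back to the route at 23.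

Step 3 (one-pot partial reduction and Grignard addition). The risks are over-reduction of 5 to the primary alcohol and incomplete trapping of the aldehyde. The fallback replaces partial reduction by acyl substitution followed by 1,2-reduction. It sets out from 5. MeNH(OMe)·HCl and iPrMgCl in THF at −20 °C give (4E)-N-methoxy-N,4-dimethylnon-4-en-8-ynamide F1. Isopropenylmagnesium bromide 2 at 0 °C gives (6E)-2,6-dimethylundeca-1,6-dien-10-yn-3-one F2. Luche reduction (NaBH4, CeCl3·7H2O, MeOH, −78 °C) reduces the enone 1,2 and comes back to the route at 7.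

Further compounds
F1 | step 3 | (4E)-N-methoxy-N,4-dimethylnon-4-en-8-ynamide | CON(C)C(=O)CC/C(C)=C/CCC#C
F2 | step 3 | (6E)-2,6-dimethylundeca-1,6-dien-10-yn-3-one | C=C(C)C(=O)CC/C(C)=C/CCC#C
F3 | step 7 | rac-methyl (6E,10E)-2,6,10-trimethyl-3-oxopentadeca-6,10-dien-14-ynoate | COC(=O)C(C)C(=O)CC/C(C)=C/CC/C(C)=C/CCC#C
F4 | step 7 | rac-methyl 3-oxo-15,16-dinorlabd-8(17)-en-13-yn-19-oate (both enantiomers) | C=C1CC[C@@H]2[C@](C)(CCC(=O)[C@]2(C)C(=O)OC)[C@H]1CCC#C.C=C1CC[C@H]2[C@@](C)(CCC(=O)[C@@]2(C)C(=O)OC)[C@@H]1CCC#C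
F5 | step 7 | methyl 3α-hydroxy-15,16-dinorlabd-8(17)-en-13-yn-19-oate | C=C1CC[C@@H]2[C@](C)(CC[C@@H](O)[C@]2(C)C(=O)OC)[C@H]1CCC#C
F6 | step 7 | methyl (3R)-3-hydroxy-ent-15,16-dinorlabd-8(17)-en-13-yn-19-oate (equatorial alcohol of the mirror-image series) | C=C1CC[C@H]2[C@@](C)(CC[C@@H](O)[C@@]2(C)C(=O)OC)[C@@H]1CCC#C
F7 | step 11 | methyl 3α-hydroxy-15,16-dinorlabd-8(17)-en-13-yn-19-oate | C=C1CC[C@@H]2[C@](C)(CC[C@@H](O)[C@]2(C)C(=O)OC)[C@H]1CCC#C
F8 | step 11 | methyl (13E)-3α,15-dihydroxylabda-8(17),13-dien-19-oate | C=C1CC[C@@H]2[C@](C)(CC[C@@H](O)[C@]2(C)C(=O)OC)[C@H]1CC/C(C)=C/CO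
F9 | step 11 | methyl (13R,14R)-13,14-epoxy-3α,15-dihydroxylabd-8(17)-en-19-oate | C=C1CC[C@@H]2[C@](C)(CC[C@@H](O)[C@]2(C)C(=O)OC)[C@H]1CC[C@@]1(C)O[C@@H]1CO
F10 | step 11 | methyl (13R,14S)-13,14-epoxy-3α-hydroxy-15-oxolabd-8(17)-en-19-oate | C=C1CC[C@@H]2[C@](C)(CC[C@@H](O)[C@]2(C)C(=O)OC)[C@H]1CC[C@@]1(C)O[C@@H]1C=O
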